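The solubility 0.083 M is the number I hang this flask on.

    starting material + starting material ⇌ target (K1 = 1.45 L mol⁻¹, k1 = 0.572 L mol⁻¹ s⁻¹)
    solid substrate ⇌ starting material, rate k2*(cs2 - [starting material]) while solid is left; crystals form when [starting material] > cs2 (cs2 = 0.083 M, k2 = 0.0765 s⁻¹)
    target ⇌ isomer of the product (K3 = 0.441, k3 = 0.0165 s⁻¹)

solid substrate 0.50 M; time 80 s

- Wednesday's: doubling the solubility in step 2, all else as stated
- Monday's: doubling the dissolution coefficient of step 2, all else as stated

- in percentages every species weighs as the solid substrate in it: one target or isomer of the product counts as two
- two of one species on the left: rate k times its square, two consumed each time
- as a solid, counted per litre of solution: solid substrate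
- at the start none of the solid substrate is in solution
- run time (flask): 80 s

1. amount of target at 80 s, in percent of the solid substrate charged
2. the change that raises the amount of target at 80 s, in percent of the solid substrate charged most ("none" if none brings more than 2 percentage points) (Wednesday's / Monday's / none)
3. amount of target at 80 s, in percent of the solid substrate charged, after Wednesday's

I build the flask up one step at a time, writing S for the solubility and K for the equilibrium constant of the first step. The first step by itself gives nothing, since no solid substrate is in solution at the start. Adding the dissolving changes that: its time, 13.1 s, is shorter than the run, so starting material climbs towards S. Target then heads for K times S squared, 0.009989 M. I carry this as the saturation ceiling, the target in equilibrium with a saturated solution, counted twice against the charge: 4.00%.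

The isomer step comes last. It stands isomer of the product at 0.441 times the target, and dissolving solid substrate has to pay for that. So I go round once more and put the first answer back in. Saturation plus twice the target and isomer of the product needs 0.112 M dissolved, less than the charge of 0.50 M. Solid substrate is therefore not the limiting reagent, and the ceiling stands.

Wednesday's raises the ceiling to 16.0%, and its budget of 0.281 M still fits the charge. Monday's leaves the ceiling where it is, so I expect less than 2 percentage points from it. I commit to Wednesday's, with answers under the two ceilings.

The forecast gives numbers where I give bounds: 3.75% (from 3.6% to 3.9%), 14.2% (from 13.5% to 14.9%), and Wednesday's. Its ground is the same as mine: “Solid never runs out”.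

The flask gives 3.75%, which is 0.25 points below the ceiling, and 14.1% after Wednesday's, which gains 10 points against 0.19 points for Monday's. One change that puts the forecast's range wrong is a smaller charge: 0.214 M is the nearest amount of solid substrate below the present one at which the answer has moved by 5 points. In a thin flask with 0.12 M of solid substrate, the budget 0.112 M still fits and the ceiling is 16.6%. That flask holds 15.6% of target at 80 s, with 11.3% still solid.

(The rate constants were drawn at random within sensible limits, and the outcome is calculated.)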